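## The problem

The target joins three oxygenated aryl units. A tetrahydrofuran (O1, C2–C5) carries ring A (the 3,5-dimethoxy-4-oxyphenyl group) at C2, a hydroxymethyl group at C3 and a 4-hydroxy-3,5-dimethoxybenzoyl group at C4. The phenolic oxygen of ring A is the ether oxygen of an erythro guaiacylglycerol chain (C7''–C9''). Five stereocentres must be set: C2 (S), C3 (R) and C4 (S), all trans on the ring, and C7'' (R) and C8'' (S) in the chain. C3 is the only ring centre that cannot be corrected later. C4 is α to the ketone and settles trans to the C3 substituent under thermodynamic control, and C2, a benzylic ether carbon, is best fixed in the ring-forming event. The chain centres are remote from the ring and need reagent control. The 4-aroyl tetrahydrofuran is a β-alkoxy ketone (epimerisation, retro-oxa-Michael opening), C2–O1 and the C7'' carbinol are benzylic C–O bonds para to oxygen (acid, hydrogenolysis, quinone methide formation once the phenols are free), and no hydride step is possible once the ketone is present. The key step rests on one feature: C2 is a benzylic donor carbon and C4 an acceptor carbon at the carboxyl level, both attached to C3, and O1–C5H2 is one molecule of formaldehyde, so the ring is a formal (3+2) adduct of a donor–acceptor cyclopropane and CH2=O.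

## Retrosynthesis

**Deprotection.** Target 30 is traced to the tribenzyl ether 29 by cutting three O–benzyl bonds. Benzyl groups on the two phenols and the primary alcohol survive every earlier step and fall in one operation. The forward step must spare the ring C2–O1 bond, the C7'' carbinol and the aryl ketone.

**Aryl ketone.** 29 is cut between the ketone carbon and the syringyl ring, giving the Weinreb amide 26 and the aryllithium 28 (from bromide 27, from phenol 1). The neighbouring cut, C4–C(=O), would need an acyl anion and a leaving group on the ring. Making the ketone earlier would expose it to the hydride of step 15. The precursor keeps C4 at the carboxyl level inherited from the malonate. The forward reaction must stop at mono-addition and tolerate the free diol.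

**Side chain.** 26 is traced through the inverted ester 24 to the aldol adduct 23, which is cut at C7''–C8'' into imide 20 and aldehyde 21. Forming the O–C8'' bond instead, by substitution at a secondary carbon flanked by two oxygenated carbons with a di-ortho-substituted phenol, was judged unreliable. The auxiliary-controlled aldol sets C8'' correctly but gives the syn (threo) pair, so inversion at C7'' (23 to 24) is added to reach the erythro array. The forward steps need a Z enolate, inversion without elimination, and reductive removal of the auxiliary beside a Weinreb amide.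

**Aryl ether.** 20 is cut at the phenol O–CH2 bond into phenol 18 and the chloroacetyl imide 19. Substitution at a primary α-halo carbonyl carbon is the one etherification a hindered 2,6-dimethoxyphenoxide does well, and it brings in the auxiliary at the same time.

**C4 adjustment.** 18 goes back through the all-trans phenol ester 17 and the ester mixture 16 to diester 15. One ester carbon is excised, C4 is equilibrated under control of C3, the silyl ether is removed and the ester becomes the Weinreb amide. No skeletal bond is made.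

**Key disconnection.** 15 is cut at O1–C2 and C4–C5 into the cis cyclopropane 13 and formaldehyde 14. Against stepwise etherification routes, this closes the ring and fixes C2 relative to C3 in one catalytic, stereospecific step. The precursor has two stereocentres and one ring less functionality. The forward reaction must invert cleanly at the benzylic carbon and outrun formaldehyde oligomerisation.

**Cyclopropane.** 13 is cut at both bonds to the malonate carbon, giving the cis cyclic sulfate 10 (from diol 8) and dimethyl malonate 11. Two SN2 displacements invert both carbons, so the erythro diol gives the cis ring whichever carbon is attacked first. Carbene transfer to a Z-alkene would need an enantioselective catalyst for a symmetric carbene on a cis alkene and is kept as a fallback. Osmium-catalysed asymmetric dihydroxylation of the Z-alkene was set aside because cis-disubstituted alkenes are the poorest substrate class for that reaction.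

**Erythro diol.** 8 comes from the α-hydroxy ketone 7 by chelation-controlled reduction, and 7 from Weinreb amide 5 and aryllithium 6 (from bromide 2, from phenol 1). The C2 carbinol of 5 is taken from O-benzyl-L-serine 3 through hydroxy acid 4, so the enantiomeric purity of the core rests on the chiral pool and on one well-understood diastereoselective reduction.

## Roads not taken

Alternative 1: The cut runs through C4–C(=O) and C2–C3; the O1–C2 bridge is left for a later cycloetherification. Forward, the 2-lithio derivative of the aryl dithiane A3 adds to the β-carbon of the menthyloxy butenolide A2 anti to the acetal substituent, and the lactone enolate is trapped by aldehyde A4 to give the trans lactone A1.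
- Merits: three-component convergence with both aryl groups and every core carbon in one operation; a cheap, recoverable chiral controller; the ketone is masked as a dithiane that would also survive hydride.
- Weak points: no ring is closed, so lactone reduction and a cationic closure of C5–OH onto the benzylic C2 carbinol must follow, with C2 set thermodynamically. The trans relationship in A1 maps onto a 3,4-cis tetrahydrofuran, so C4 must be epimerised once the ketone is unmasked. The dithiane must be hydrolysed in the presence of three electron-rich arenes and an allyl ether.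
- Comparison: in convergence and step count to the aroyl-bearing core this road is at least as good as the chosen one, and it avoids a late organolithium addition. The chosen plan sets against it a single catalytic, stereospecific step for ring closure and C2, no thioacetal removal, and no stoichiometric auxiliary for the core.

Alternative 2: The cut is C3–C4. Forward, Cp2TiCl (trivalent titanium) opens the oxirane of the epoxy cinnamyl ether A6 to a β-titanoxy radical at C3, which adds 5-exo-trig to the styrenyl double bond; reduction of the benzylic radical gives tetrahydrofuran A5.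
- Merits: short and mild; the C3 hydroxymethyl group is delivered free; the allyl and silyl ethers on the two phenols are already differentiated for the later steps.
- Weak points: the C4 substituent arrives as a benzylic CH2, so a benzylic oxidation is needed in a molecule with a second, more activated benzylic C–H (C2–H, α to the ring oxygen) and three electron-rich rings. The ring is 3,4-cis, so C4 must be epimerised after oxidation. Absolute configuration rests on an enantiopure epoxy alcohol, and the C2/C3 selectivity is conformational.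
- Comparison: this road reaches the ring in fewer steps and with less protecting-group traffic, which is better. The chosen plan sets against it the correct oxidation level at C4 from the outset (acyl substitution, no C–H oxidation) and a stereospecific origin for C2.

Alternative 3: The cut is O1–C5. Forward, a chiral catalyst with a peroxide inserts oxygen into one of the two enantiotopic ring bonds of cyclobutanone A8 to give lactone A7, which sets C4. The lactone carbonyl then has to become C2 by aryl addition and lactol reduction, and the α-carbon (C3) has to be hydroxymethylated.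
- Merits: a catalytic asymmetric step; the acyl group is in place from the start as a ketal, so no late organolithium addition is needed.
- Weak points: the only stereocentre it sets is the one that is epimerisable in the target. C3 and C2 must still be built by lactone enolate chemistry and reduction of an oxocarbenium ion, where only the C3 substituent distinguishes the faces. The ketal must survive the Lewis acid of that reduction. A7 as drawn is the (R)-lactone, which maps onto the antipode of the target at C4, so the other catalyst enantiomer would be required.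
- Comparison: this road is better in relying on one catalytic source of chirality. The chosen plan sets against it that the robust centre C3 carries the chirality and that C2 and the ring arise together.

Key step: step 8

Remark: the tetrahydrofuran is numbered O1, C2 (aryl), C3 (CH2O), C4 (acyl), C5 throughout and the glycerol chain C7'' (carbinol), C8'' (aryl ether), C9'' (CH2OH); reagents 19 and 21 are taken as commercial and formaldehyde 14 is supplied as paraformaldehyde.

## Steps

Step 1
Reactants: 1 4-bromo-2,6-dimethoxyphenol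
Product: 2 (4-bromo-2,6-dimethoxyphenoxy)triisopropylsilane
Conditions: TIPSCl, imidazole, DMF, 40 °C
Reagents that add atoms: triisopropylsilyl chloride, CC(C)[Si](Cl)(C(C)C)C(C)C
Why: O-silylation of the phenol; the bulky silyl ether withstands organolithium, Lewis acid and hydride steps and is removable without touching benzyl ethers.

Step 2
Reactants: 3 O-benzyl-L-serine
Product: 4 (S)-3-(benzyloxy)-2-hydroxypropanoic acid
Conditions: NaNO2, 1 M aq. H2SO4, 0 °C → rt
Reagents that add atoms: water, O
Why: Diazotisation of an α-amino acid; the carboxylate displaces N2 to an α-lactone that water opens, two inversions giving net retention, so the (S) centre of serine becomes the (S) carbinol.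

Step 3
Reactants: 4 (S)-3-(benzyloxy)-2-hydroxypropanoic acid
Product: 5 (S)-3-(benzyloxy)-2-hydroxy-N-methoxy-N-methylpropanamide
Conditions: MeNHOMe·HCl, EDC·HCl, HOBt, N-methylmorpholine, CH2Cl2, 0 °C → rt
Reagents that add atoms: N,O-dimethylhydroxylamine hydrochloride, CNOC.Cl
Why: Carbodiimide amide coupling to the Weinreb amide; the α-hydroxy acid has no oxazolone pathway, so the stereocentre is not at risk.

Step 4
Reactants: 2 (4-bromo-2,6-dimethoxyphenoxy)triisopropylsilane; 5 (S)-3-(benzyloxy)-2-hydroxy-N-methoxy-N-methylpropanamide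
Product: 7 (S)-3-(benzyloxy)-1-[3,5-dimethoxy-4-(triisopropylsilyloxy)phenyl]-2-hydroxypropan-1-one, via aryllithium 6 (not isolated)
Conditions: 2 (2.3 equiv), n-BuLi (2.2 equiv), THF, −78 °C; then 5, −78 → 0 °C; aq. NH4Cl
Reagents that add atoms: n-butyllithium, [Li]CCCC (lithium in 6 only)
Why: Bromine–lithium exchange followed by Weinreb ketone synthesis; one equivalent of 6 is spent on the hydroxyl proton, and the chelated tetrahedral intermediate releases the ketone only on work-up, which prevents over-addition and enolisation of the α-centre.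

Step 5
Reactants: 7 (S)-3-(benzyloxy)-1-[3,5-dimethoxy-4-(triisopropylsilyloxy)phenyl]-2-hydroxypropan-1-one
Product: 8 (1R,2S)-3-(benzyloxy)-1-[3,5-dimethoxy-4-(triisopropylsilyloxy)phenyl]propane-1,2-diol
Conditions: Zn(BH4)2, Et2O, −20 → 0 °C
Reagents that add atoms: none
Why: Chelation-controlled ketone reduction; zinc bridges the carbonyl and α-hydroxyl oxygens and hydride enters from the face of the α-hydrogen (Cram chelate model), giving the anti (erythro) diol with the new C1 centre R.

Step 6
Reactants: 8 (1R,2S)-3-(benzyloxy)-1-[3,5-dimethoxy-4-(triisopropylsilyloxy)phenyl]propane-1,2-diol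
Product: 10 (4S,5R)-4-[(benzyloxy)methyl]-5-[3,5-dimethoxy-4-(triisopropylsilyloxy)phenyl]-1,3,2-dioxathiolane 2,2-dioxide, via cyclic sulfite 9 (not isolated)
Conditions: SOCl2, Et3N, CH2Cl2, 0 °C; then RuCl3·xH2O (1 mol %), NaIO4, MeCN–H2O, 0 °C, short contact
Reagents that add atoms: thionyl chloride, ClS(Cl)=O; sodium periodate, [Na+].[O-]I(=O)(=O)=O
Why: Cyclic sulfite formation and RuO4-catalysed oxidation to the cyclic sulfate; no C–O bond is broken, so both configurations of 8 are retained, and the oxidation is kept cold and brief to spare the electron-rich ring and the benzyl ether.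

Step 7
Reactants: 10 (4S,5R)-4-[(benzyloxy)methyl]-5-[3,5-dimethoxy-4-(triisopropylsilyloxy)phenyl]-1,3,2-dioxathiolane 2,2-dioxide; 11 dimethyl malonate
Product: 13 dimethyl (2R,3R)-2-[(benzyloxy)methyl]-3-[3,5-dimethoxy-4-(triisopropylsilyloxy)phenyl]cyclopropane-1,1-dicarboxylate, via sulfate monoester 12 (not isolated)
Conditions: NaH (2.2 equiv), DME, 0 °C → rt, then 70 °C
Reagents that add atoms: sodium hydride, [Na+].[H-] (sodium in 12 only)
Why: Double nucleophilic displacement of a cyclic sulfate by malonate (SN2 opening, then 3-exo-tet closure on the sulfate monoester); each carbon is inverted once, so the erythro-derived cis sulfate gives the cis (2R,3R) cyclopropane whichever carbon is attacked first.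

Step 8
Reactants: 13 dimethyl (2R,3R)-2-[(benzyloxy)methyl]-3-[3,5-dimethoxy-4-(triisopropylsilyloxy)phenyl]cyclopropane-1,1-dicarboxylate; 14 formaldehyde (as paraformaldehyde)
Product: 15 dimethyl (2S,3R)-3-[(benzyloxy)methyl]-2-[3,5-dimethoxy-4-(triisopropylsilyloxy)phenyl]tetrahydrofuran-4,4-dicarboxylate
Conditions: (CH2O)n (5 equiv), Sn(OTf)2 (10 mol %), ClCH2CH2Cl, rt → 40 °C
Reagents that add atoms: none
Why: Sn(OTf)2 (divalent tin) chelates the geminal ester carbonyls of 13 and polarises the C1–C2 bond, the oxygen of monomeric formaldehyde, released from the polymer by the same Lewis acid, attacks the benzylic carbon in an SN2-like manner with inversion inside a tight ion pair, and the tin malonate enolate then adds to the oxocarbenium carbon to form C4–C5. The closest known reaction type is the Lewis-acid-catalysed (3+2) annulation of 2-aryl and 2,3-disubstituted cyclopropane-1,1-diesters with aldehydes to tetrahydrofurans, of which formaldehyde is an unhindered member. The single ring is closed by this aldol-type attack of the enolate carbon on the O-alkyl oxocarbenium ion, formally a 5-endo-trig closure at the C=O+ unit (5-enolexo for the enolate), made possible by the envelope geometry of the tethered ion pair. The one new stereocentre, C2, is controlled by the configuration of the same carbon in 13: inversion converts the cis arrangement of aryl and benzyloxymethyl groups into the 2,3-trans ring, C3 is carried through unchanged, and C4 and C5 are not stereogenic. The step needs stereospecific opening without a free benzylic cation and annulation in preference to formaldehyde oligomerisation; the first is secured by the donor, whose para silyloxy group is twisted out of conjugation by the two flanking methoxy groups, and by a mild catalyst near room temperature, the second by an excess of the aldehyde source and dilution. If some ionisation did occur, capture of the cation anti to the C3 substituent would lead to the same 2,3-trans isomer.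

Step 9
Reactants: 15 dimethyl (2S,3R)-3-[(benzyloxy)methyl]-2-[3,5-dimethoxy-4-(triisopropylsilyloxy)phenyl]tetrahydrofuran-4,4-dicarboxylate
Product: 16 methyl (2S,3R,4RS)-3-[(benzyloxy)methyl]-2-[3,5-dimethoxy-4-(triisopropylsilyloxy)phenyl]tetrahydrofuran-4-carboxylate (C4 epimer mixture)
Conditions: LiCl (3 equiv), H2O (2 equiv), DMSO, 140 °C
Reagents that add atoms: none
Why: Krapcho dealkoxycarbonylation; chloride demethylates one ester, the carboxylate loses CO2 and the enolate is protonated. Protonation at C4 is not expected to be selective, so C4 is settled in step 10.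

Step 10
Reactants: 16 methyl (2S,3R,4RS)-3-[(benzyloxy)methyl]-2-[3,5-dimethoxy-4-(triisopropylsilyloxy)phenyl]tetrahydrofuran-4-carboxylate
Product: 17 methyl (2S,3R,4S)-3-[(benzyloxy)methyl]-2-(4-hydroxy-3,5-dimethoxyphenyl)tetrahydrofuran-4-carboxylate
Conditions: NaOMe (3 equiv), MeOH–THF, 50 °C; aq. NH4Cl
Reagents that add atoms: none
Why: Base-mediated epimerisation through the ester enolate places the ester trans to the C3 substituent (C4 set as S under thermodynamic control by C3, giving the all-trans ring). Methoxide also cleaves the aryl silyl ether by attack at silicon (silyl ether methanolysis), so the phenol is freed in the same operation.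

Step 11
Reactants: 17 methyl (2S,3R,4S)-3-[(benzyloxy)methyl]-2-(4-hydroxy-3,5-dimethoxyphenyl)tetrahydrofuran-4-carboxylate
Product: 18 (2S,3R,4S)-3-[(benzyloxy)methyl]-2-(4-hydroxy-3,5-dimethoxyphenyl)-N-methoxy-N-methyltetrahydrofuran-4-carboxamide
Conditions: MeNHOMe·HCl (3 equiv), iPrMgCl (7 equiv), THF, −20 → 0 °C
Reagents that add atoms: N,O-dimethylhydroxylamine hydrochloride, CNOC.Cl
Why: Ester aminolysis by the chloromagnesium amide of MeNHOMe gives the Weinreb amide; the phenol is held as its magnesium phenoxide and the low temperature avoids enolisation at C4.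

Step 12
Reactants: 18 (2S,3R,4S)-3-[(benzyloxy)methyl]-2-(4-hydroxy-3,5-dimethoxyphenyl)-N-methoxy-N-methyltetrahydrofuran-4-carboxamide; 19 (R)-4-benzyl-3-(2-chloroacetyl)oxazolidin-2-one
Product: 20 (2S,3R,4S)-2-(4-{2-[(4R)-4-benzyl-2-oxooxazolidin-3-yl]-2-oxoethoxy}-3,5-dimethoxyphenyl)-3-[(benzyloxy)methyl]-N-methoxy-N-methyltetrahydrofuran-4-carboxamide
Conditions: K2CO3, NaI (10 mol %), acetone, 50 °C
Reagents that add atoms: none
Why: Williamson ether synthesis; the hindered phenoxide attacks the primary α-halo carbonyl carbon (iodide exchange in situ, Finkelstein), a substitution that is fast even for di-ortho-substituted phenols.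

Step 13
Reactants: 20 (2S,3R,4S)-2-(4-{2-[(4R)-4-benzyl-2-oxooxazolidin-3-yl]-2-oxoethoxy}-3,5-dimethoxyphenyl)-3-[(benzyloxy)methyl]-N-methoxy-N-methyltetrahydrofuran-4-carboxamide; 21 4-(benzyloxy)-3-methoxybenzaldehyde
Product: 23 (2S,3R,4S)-2-(4-{[(1S,2R)-1-[4-(benzyloxy)-3-methoxyphenyl]-3-[(4R)-4-benzyl-2-oxooxazolidin-3-yl]-1-hydroxy-3-oxopropan-2-yl]oxy}-3,5-dimethoxyphenyl)-3-[(benzyloxy)methyl]-N-methoxy-N-methyltetrahydrofuran-4-carboxamide, via boron enolate 22 (not isolated)
Conditions: Bu2BOTf (1.3 equiv), iPr2NEt (1.5 equiv), CH2Cl2, −78 → 0 °C; then 21, −78 → 0 °C; pH 7 buffer, MeOH, H2O2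
Reagents that add atoms: dibutylboron triflate, CCCCB(CCCC)OS(=O)(=O)C(F)(F)F (boron in 22 only)
Why: Evans syn-aldol reaction; the Z boron enolate 22 reacts through a closed chair (Zimmerman–Traxler) transition state on the face away from the benzyl group of the (R)-auxiliary. This sets C8'' in the configuration of the target and C7'' as its epimer (syn pair); the Weinreb amide is not enolised by Bu2BOTf/amine.

Step 14
Reactants: 23 (the syn aldol adduct)
Product: 24 (1R,2R)-1-[4-(benzyloxy)-3-methoxyphenyl]-3-[(4R)-4-benzyl-2-oxooxazolidin-3-yl]-2-({4-[(2S,3R,4S)-3-[(benzyloxy)methyl]-4-[methoxy(methyl)carbamoyl]tetrahydrofuran-2-yl]-2,6-dimethoxyphenyl}oxy)-3-oxopropyl 4-nitrobenzoate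
Conditions: 4-O2NC6H4CO2H, PPh3, DIAD, THF, 0 °C → rt
Reagents that add atoms: 4-nitrobenzoic acid, OC(=O)c1ccc(cc1)[N+](=O)[O-]
Why: Mitsunobu reaction; SN2 displacement of the activated benzylic oxygen by 4-nitrobenzoate inverts C7'' to R and turns the syn (threo) pair into the anti (erythro) pair. C8'' is protected from enolisation by the allylic strain of the N-acyloxazolidinone.

Step 15
Reactants: 24 (the inverted 4-nitrobenzoate)
Product: 26 (2S,3R,4S)-2-(4-{[(1R,2S)-1-[4-(benzyloxy)-3-methoxyphenyl]-1,3-dihydroxypropan-2-yl]oxy}-3,5-dimethoxyphenyl)-3-[(benzyloxy)methyl]-N-methoxy-N-methyltetrahydrofuran-4-carboxamide, via hydroxy ester 25 (not isolated)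
Conditions: NaBH4, THF–H2O, 0 °C → rt; then K2CO3, MeOH, rt
Reagents that add atoms: none
Why: Reductive cleavage of the N-acyloxazolidinone by NaBH4 at the exocyclic imide carbonyl gives the C9'' alcohol and frees the auxiliary, and methanolysis (transesterification) then removes the 4-nitrobenzoate; the Weinreb amide is inert to both reagents and neither stereocentre is touched.

Step 16
Reactants: 1 4-bromo-2,6-dimethoxyphenol
Product: 27 2-(benzyloxy)-5-bromo-1,3-dimethoxybenzene
Conditions: BnBr, K2CO3, DMF, 60 °C
Reagents that add atoms: benzyl bromide, BrCc1ccccc1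
Why: Williamson O-benzylation of the phenol; supplies the aryl donor for the ketone with a protecting group that falls in the last step.

Step 17
Reactants: 26 (the Weinreb amide diol); 27 2-(benzyloxy)-5-bromo-1,3-dimethoxybenzene
Product: 29 [(2S,3R,4S)-2-(4-{[(1R,2S)-1-[4-(benzyloxy)-3-methoxyphenyl]-1,3-dihydroxypropan-2-yl]oxy}-3,5-dimethoxyphenyl)-3-[(benzyloxy)methyl]tetrahydrofuran-4-yl][4-(benzyloxy)-3,5-dimethoxyphenyl]methanone, via aryllithium 28 (not isolated)
Conditions: 27 (3.6 equiv), n-BuLi (3.5 equiv), THF, −78 °C; then 26, −78 → −20 °C; aq. NH4Cl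
Reagents that add atoms: n-butyllithium, [Li]CCCC (lithium in 28 only)
Why: Weinreb ketone synthesis; two equivalents of 28 convert the diol into its dilithium alkoxide and a third adds to the amide, the chelated tetrahedral intermediate releasing the ketone only on work-up so that no tertiary alcohol forms. C4 keeps the trans configuration, which is also the thermodynamic one for the ketone.

Step 18
Reactants: 29 (the tribenzyl ether)
Product: 30 [(2S,3R,4S)-2-(4-{[(1R,2S)-1,3-dihydroxy-1-(4-hydroxy-3-methoxyphenyl)propan-2-yl]oxy}-3,5-dimethoxyphenyl)-3-(hydroxymethyl)tetrahydrofuran-4-yl](4-hydroxy-3,5-dimethoxyphenyl)methanone (CNP0236429.1)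
Conditions: H2 (1 atm), Pd/C (10 wt %), EtOAc–MeOH, rt, stopped after three equivalents of H2
Reagents that add atoms: none
Why: Hydrogenolysis of the three O-benzyl groups; aryl and primary alkyl benzyl ethers should be cleaved faster than the ring benzylic C–O bond, the benzylic alcohol and the electron-rich aryl ketone under neutral conditions at atmospheric pressure.

## Compound list

1 | 4-bromo-2,6-dimethoxyphenol | COc1cc(Br)cc(OC)c1O | starting material
2 | (4-bromo-2,6-dimethoxyphenoxy)triisopropylsilane | COc1cc(Br)cc(OC)c1O[Si](C(C)C)(C(C)C)C(C)C | intermediate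
3 | O-benzyl-L-serine | N[C@@H](COCc1ccccc1)C(=O)O | starting material
4 | (S)-3-(benzyloxy)-2-hydroxypropanoic acid | OC(=O)[C@@H](O)COCc1ccccc1 | intermediate
5 | (S)-3-(benzyloxy)-2-hydroxy-N-methoxy-N-methylpropanamide | CON(C)C(=O)[C@@H](O)COCc1ccccc1 | intermediate
6 | [3,5-dimethoxy-4-(triisopropylsilyloxy)phenyl]lithium | [Li]c1cc(OC)c(O[Si](C(C)C)(C(C)C)C(C)C)c(OC)c1 | intermediate (not isolated)
7 | (S)-3-(benzyloxy)-1-[3,5-dimethoxy-4-(triisopropylsilyloxy)phenyl]-2-hydroxypropan-1-one | COc1cc(C(=O)[C@@H](O)COCc2ccccc2)cc(OC)c1O[Si](C(C)C)(C(C)C)C(C)C | intermediate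
8 | (1R,2S)-3-(benzyloxy)-1-[3,5-dimethoxy-4-(triisopropylsilyloxy)phenyl]propane-1,2-diol (erythro) | COc1cc([C@@H](O)[C@@H](O)COCc2ccccc2)cc(OC)c1O[Si](C(C)C)(C(C)C)C(C)C | intermediate
9 | (4S,5R)-4-[(benzyloxy)methyl]-5-[3,5-dimethoxy-4-(triisopropylsilyloxy)phenyl]-1,3,2-dioxathiolane 2-oxide (cis, both sulfur epimers) | COc1cc([C@H]2OS(=O)O[C@H]2COCc2ccccc2)cc(OC)c1O[Si](C(C)C)(C(C)C)C(C)C | intermediate (not isolated)
10 | (4S,5R)-4-[(benzyloxy)methyl]-5-[3,5-dimethoxy-4-(triisopropylsilyloxy)phenyl]-1,3,2-dioxathiolane 2,2-dioxide (cis cyclic sulfate) | COc1cc([C@H]2OS(=O)(=O)O[C@H]2COCc2ccccc2)cc(OC)c1O[Si](C(C)C)(C(C)C)C(C)C | intermediate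
11 | dimethyl malonate | COC(=O)CC(=O)OC | starting material
12 | sodium (2R,3S)-1-(benzyloxy)-3-[3,5-dimethoxy-4-(triisopropylsilyloxy)phenyl]-5-methoxy-4-(methoxycarbonyl)-5-oxopentan-2-yl sulfate (drawn for first attack at the benzylic carbon) | COc1cc([C@H](C(C(=O)OC)C(=O)OC)[C@H](COCc2ccccc2)OS(=O)(=O)[O-])cc(OC)c1O[Si](C(C)C)(C(C)C)C(C)C.[Na+] | intermediate (not isolated)
13 | dimethyl (2R,3R)-2-[(benzyloxy)methyl]-3-[3,5-dimethoxy-4-(triisopropylsilyloxy)phenyl]cyclopropane-1,1-dicarboxylate (aryl and benzyloxymethyl cis) | COc1cc([C@H]2[C@@H](COCc3ccccc3)C2(C(=O)OC)C(=O)OC)cc(OC)c1O[Si](C(C)C)(C(C)C)C(C)C | intermediate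
14 | formaldehyde (from paraformaldehyde) | C=O | starting material
15 | dimethyl (2S,3R)-3-[(benzyloxy)methyl]-2-[3,5-dimethoxy-4-(triisopropylsilyloxy)phenyl]tetrahydrofuran-4,4-dicarboxylate (2,3-trans) | COc1cc([C@H]2OCC(C(=O)OC)(C(=O)OC)[C@@H]2COCc2ccccc2)cc(OC)c1O[Si](C(C)C)(C(C)C)C(C)C | intermediate
16 | methyl (2S,3R,4RS)-3-[(benzyloxy)methyl]-2-[3,5-dimethoxy-4-(triisopropylsilyloxy)phenyl]tetrahydrofuran-4-carboxylate (C4 epimer mixture) | COc1cc([C@H]2OCC(C(=O)OC)[C@@H]2COCc2ccccc2)cc(OC)c1O[Si](C(C)C)(C(C)C)C(C)C | intermediate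
17 | methyl (2S,3R,4S)-3-[(benzyloxy)methyl]-2-(4-hydroxy-3,5-dimethoxyphenyl)tetrahydrofuran-4-carboxylate (all-trans) | COc1cc([C@H]2OC[C@@H](C(=O)OC)[C@@H]2COCc2ccccc2)cc(OC)c1O | intermediate
18 | (2S,3R,4S)-3-[(benzyloxy)methyl]-2-(4-hydroxy-3,5-dimethoxyphenyl)-N-methoxy-N-methyltetrahydrofuran-4-carboxamide | COc1cc([C@H]2OC[C@@H](C(=O)N(C)OC)[C@@H]2COCc2ccccc2)cc(OC)c1O | intermediate
19 | (R)-4-benzyl-3-(2-chloroacetyl)oxazolidin-2-one | O=C(CCl)N1[C@H](Cc2ccccc2)COC1=O | starting material
20 | (2S,3R,4S)-2-(4-{2-[(4R)-4-benzyl-2-oxooxazolidin-3-yl]-2-oxoethoxy}-3,5-dimethoxyphenyl)-3-[(benzyloxy)methyl]-N-methoxy-N-methyltetrahydrofuran-4-carboxamide | COc1cc([C@H]2OC[C@@H](C(=O)N(C)OC)[C@@H]2COCc2ccccc2)cc(OC)c1OCC(=O)N1[C@H](Cc2ccccc2)COC1=O | intermediate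
21 | 4-(benzyloxy)-3-methoxybenzaldehyde | COc1cc(C=O)ccc1OCc1ccccc1 | starting material
22 | Z dibutylboron enolate of 20 (aryloxy group and O–B cis) | COc1cc([C@H]2OC[C@@H](C(=O)N(C)OC)[C@@H]2COCc2ccccc2)cc(OC)c1O/C=C(\OB(CCCC)CCCC)N1[C@H](Cc2ccccc2)COC1=O | intermediate (not isolated)
23 | (2S,3R,4S)-2-(4-{[(1S,2R)-1-[4-(benzyloxy)-3-methoxyphenyl]-3-[(4R)-4-benzyl-2-oxooxazolidin-3-yl]-1-hydroxy-3-oxopropan-2-yl]oxy}-3,5-dimethoxyphenyl)-3-[(benzyloxy)methyl]-N-methoxy-N-methyltetrahydrofuran-4-carboxamide (syn aldol) | COc1cc([C@H](O)[C@H](C(=O)N2[C@H](Cc3ccccc3)COC2=O)Oc2c(OC)cc([C@H]3OC[C@@H](C(=O)N(C)OC)[C@@H]3COCc3ccccc3)cc2OC)ccc1OCc1ccccc1 | intermediate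
24 | (1R,2R)-1-[4-(benzyloxy)-3-methoxyphenyl]-3-[(4R)-4-benzyl-2-oxooxazolidin-3-yl]-2-({4-[(2S,3R,4S)-3-[(benzyloxy)methyl]-4-[methoxy(methyl)carbamoyl]tetrahydrofuran-2-yl]-2,6-dimethoxyphenyl}oxy)-3-oxopropyl 4-nitrobenzoate | COc1cc([C@@H](OC(=O)c2ccc(cc2)[N+](=O)[O-])[C@H](C(=O)N2[C@H](Cc3ccccc3)COC2=O)Oc2c(OC)cc([C@H]3OC[C@@H](C(=O)N(C)OC)[C@@H]3COCc3ccccc3)cc2OC)ccc1OCc1ccccc1 | intermediate
25 | (1R,2S)-1-[4-(benzyloxy)-3-methoxyphenyl]-2-({4-[(2S,3R,4S)-3-[(benzyloxy)methyl]-4-[methoxy(methyl)carbamoyl]tetrahydrofuran-2-yl]-2,6-dimethoxyphenyl}oxy)-3-hydroxypropyl 4-nitrobenzoate | COc1cc([C@@H](OC(=O)c2ccc(cc2)[N+](=O)[O-])[C@H](CO)Oc2c(OC)cc([C@H]3OC[C@@H](C(=O)N(C)OC)[C@@H]3COCc3ccccc3)cc2OC)ccc1OCc1ccccc1 | intermediate (not isolated)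
26 | (2S,3R,4S)-2-(4-{[(1R,2S)-1-[4-(benzyloxy)-3-methoxyphenyl]-1,3-dihydroxypropan-2-yl]oxy}-3,5-dimethoxyphenyl)-3-[(benzyloxy)methyl]-N-methoxy-N-methyltetrahydrofuran-4-carboxamide (erythro) | COc1cc([C@@H](O)[C@H](CO)Oc2c(OC)cc([C@H]3OC[C@@H](C(=O)N(C)OC)[C@@H]3COCc3ccccc3)cc2OC)ccc1OCc1ccccc1 | intermediate
27 | 2-(benzyloxy)-5-bromo-1,3-dimethoxybenzene | COc1cc(Br)cc(OC)c1OCc1ccccc1 | intermediate
28 | [4-(benzyloxy)-3,5-dimethoxyphenyl]lithium | [Li]c1cc(OC)c(OCc2ccccc2)c(OC)c1 | intermediate (not isolated)
29 | [(2S,3R,4S)-2-(4-{[(1R,2S)-1-[4-(benzyloxy)-3-methoxyphenyl]-1,3-dihydroxypropan-2-yl]oxy}-3,5-dimethoxyphenyl)-3-[(benzyloxy)methyl]tetrahydrofuran-4-yl][4-(benzyloxy)-3,5-dimethoxyphenyl]methanone | COc1cc([C@@H](O)[C@H](CO)Oc2c(OC)cc([C@H]3OC[C@@H](C(=O)c4cc(OC)c(OCc5ccccc5)c(OC)c4)[C@@H]3COCc3ccccc3)cc2OC)ccc1OCc1ccccc1 | intermediate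
30 | [(2S,3R,4S)-2-(4-{[(1R,2S)-1,3-dihydroxy-1-(4-hydroxy-3-methoxyphenyl)propan-2-yl]oxy}-3,5-dimethoxyphenyl)-3-(hydroxymethyl)tetrahydrofuran-4-yl](4-hydroxy-3,5-dimethoxyphenyl)methanone | COc1cc([C@@H](O)[C@H](CO)Oc2c(OC)cc([C@H]3OC[C@@H](C(=O)c4cc(OC)c(O)c(OC)c4)[C@@H]3CO)cc2OC)ccc1O | target

## Step count and least certain steps

Total step count: 18. Longest linear sequence: 16 steps (from 3 through steps 2–15, 17 and 18).

**Step 8 (key step).** The most likely failure is that the Lewis acid is consumed by formaldehyde oligomers while the hindered cis-2,3-disubstituted ring opens slowly, so that adventitious water or triflate opens the ring instead. Partial ionisation at C2 before O-attack would erode the 2,3-trans selectivity. The fallback sets out from 13 and returns at 15, making the same two bonds stepwise. Sc(OTf)3-catalysed methanolysis opens 13 with inversion to dimethyl 2-{(2R,3S)-1-(benzyloxy)-3-[3,5-dimethoxy-4-(triisopropylsilyloxy)phenyl]-3-methoxypropan-2-yl}malonate F1. Hydroxymethylation with paraformaldehyde and catalytic DBU in THF forms the C4–C5 bond and gives the 2-(hydroxymethyl)malonate F2. Catalytic BF3·OEt2 in CH2Cl2 at low temperature then ionises the benzylic methyl ether, and the primary hydroxyl closes the ring anti to the C3 substituent to give 15.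

**Step 7.** After the first displacement, the secondary sulfate monoester must be displaced in a closure that builds a cis-trisubstituted ring. β-Elimination can compete, and if malonate enters first at the non-benzylic carbon, ionisation of the benzylic sulfate would scramble that centre. Over-oxidation of the electron-rich ring while 10 is made would add to the loss. The fallback sets out from 2 and returns at 13 by carbene transfer. Sonogashira coupling of 2 with benzyl propargyl ether (PdCl2(PPh3)2, CuI, Et3N) gives {4-[3-(benzyloxy)prop-1-yn-1-yl]-2,6-dimethoxyphenoxy}triisopropylsilane F3. Semihydrogenation over Pb-poisoned Pd/CaCO3 with quinoline gives the Z-alkene F4. Dimethyl 2-(phenyl-λ3-iodanylidene)malonate F5, made from 11 with PhI(OAc)2 and KOH, then transfers its carbene to F4 under [Cu(MeCN)4]PF6 (monovalent copper) with a C2-symmetric side-armed bis(oxazoline) ligand. The suprafacial addition keeps the cis geometry, and the ligand antipode is chosen for the (2R,3R) ring 13.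

**Step 9.** At 140 °C chloride, hydroxide or bicarbonate may cleave the aryl silyl ether, and the resulting para-oxido benzylic ether can open through a quinone methide and decompose. The fallback sets out from 10 and returns at 16, replacing hot halide by neutral palladium chemistry. Diallyl malonate and NaH convert 10 into the diallyl cyclopropane-1,1-dicarboxylate F6. The Sn(OTf)2 annulation with 14 gives the diallyl tetrahydrofuran-4,4-dicarboxylate F7. Pd(OAc)2, PPh3, HCO2H and Et3N in 1,4-dioxane (rt, then 100 °C) remove both allyl groups and decarboxylate to the 4-carboxylic acid F8 with the silyl ether intact. Me3SiCHN2 in MeOH–toluene then gives 16.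

**Step 14.** The activated benzylic oxygen may be lost by elimination toward the α-aryloxy cinnamoyl imide or by partial ionisation (retention), and the hindered carbinol may react slowly. The fallback sets out from 23 and returns at 26, inverting C7'' by oxidation and chelation-controlled reduction.
- NaBH4 in THF–H2O cleaves the auxiliary to give the threo (1S,2S) diol F9.
- TBSCl and imidazole protect the primary hydroxyl to give the silyl ether F10.
- Dess–Martin periodinane buffered with NaHCO3 gives the α-aryloxy ketone F11.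
- Zn(BH4)2 in Et2O at −30 °C, chelated between the carbonyl and aryloxy oxygens, delivers the erythro (1R,2S) alcohol F12.
- TBAF gives 26.

**Step 17.** The dilithium alkoxide of 26 may precipitate and stall the addition, and the excess aryllithium may enolise the amide at C4 and open the ring by retro-oxa-Michael elimination. The fallback sets out from 26 and returns at 29 with the diol masked. 2,2-Dimethoxypropane and PPTS give the (4R,5S)-4-aryl-2,2-dimethyl-1,3-dioxan-5-yl ether (acetonide) F13. Addition of 28 (1.3 equiv) gives the acetonide ketone F14. Aqueous acetic acid at rt then releases 29.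

## Further compounds

F1 | step 8 | dimethyl 2-{(2R,3S)-1-(benzyloxy)-3-[3,5-dimethoxy-4-(triisopropylsilyloxy)phenyl]-3-methoxypropan-2-yl}malonate | COc1cc([C@@H](OC)[C@@H](COCc2ccccc2)C(C(=O)OC)C(=O)OC)cc(OC)c1O[Si](C(C)C)(C(C)C)C(C)C
F2 | step 8 | dimethyl 2-{(2R,3S)-1-(benzyloxy)-3-[3,5-dimethoxy-4-(triisopropylsilyloxy)phenyl]-3-methoxypropan-2-yl}-2-(hydroxymethyl)malonate | COc1cc([C@@H](OC)[C@@H](COCc2ccccc2)C(CO)(C(=O)OC)C(=O)OC)cc(OC)c1O[Si](C(C)C)(C(C)C)C(C)C
F3 | step 7 | {4-[3-(benzyloxy)prop-1-yn-1-yl]-2,6-dimethoxyphenoxy}triisopropylsilane | COc1cc(C#CCOCc2ccccc2)cc(OC)c1O[Si](C(C)C)(C(C)C)C(C)C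
F4 | step 7 | (Z)-{4-[3-(benzyloxy)prop-1-en-1-yl]-2,6-dimethoxyphenoxy}triisopropylsilane | COc1cc(/C=C\COCc2ccccc2)cc(OC)c1O[Si](C(C)C)(C(C)C)C(C)C
F5 | step 7 | dimethyl 2-(phenyl-λ3-iodanylidene)malonate (iodonium ylide) | COC(=O)[C-](C(=O)OC)[I+]c1ccccc1
F6 | step 9 | diallyl (2R,3R)-2-[(benzyloxy)methyl]-3-[3,5-dimethoxy-4-(triisopropylsilyloxy)phenyl]cyclopropane-1,1-dicarboxylate | COc1cc([C@H]2[C@@H](COCc3ccccc3)C2(C(=O)OCC=C)C(=O)OCC=C)cc(OC)c1O[Si](C(C)C)(C(C)C)C(C)C
F7 | step 9 | diallyl (2S,3R)-3-[(benzyloxy)methyl]-2-[3,5-dimethoxy-4-(triisopropylsilyloxy)phenyl]tetrahydrofuran-4,4-dicarboxylate | COc1cc([C@H]2OCC(C(=O)OCC=C)(C(=O)OCC=C)[C@@H]2COCc2ccccc2)cc(OC)c1O[Si](C(C)C)(C(C)C)C(C)C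
F8 | step 9 | (2S,3R,4RS)-3-[(benzyloxy)methyl]-2-[3,5-dimethoxy-4-(triisopropylsilyloxy)phenyl]tetrahydrofuran-4-carboxylic acid | COc1cc([C@H]2OCC(C(=O)O)[C@@H]2COCc2ccccc2)cc(OC)c1O[Si](C(C)C)(C(C)C)C(C)C
F9 | step 14 | (2S,3R,4S)-2-(4-{[(1S,2S)-1-[4-(benzyloxy)-3-methoxyphenyl]-1,3-dihydroxypropan-2-yl]oxy}-3,5-dimethoxyphenyl)-3-[(benzyloxy)methyl]-N-methoxy-N-methyltetrahydrofuran-4-carboxamide (threo) | COc1cc([C@H](O)[C@H](CO)Oc2c(OC)cc([C@H]3OC[C@@H](C(=O)N(C)OC)[C@@H]3COCc3ccccc3)cc2OC)ccc1OCc1ccccc1
F10 | step 14 | (2S,3R,4S)-2-(4-{[(1S,2S)-1-[4-(benzyloxy)-3-methoxyphenyl]-3-(tert-butyldimethylsilyloxy)-1-hydroxypropan-2-yl]oxy}-3,5-dimethoxyphenyl)-3-[(benzyloxy)methyl]-N-methoxy-N-methyltetrahydrofuran-4-carboxamide | COc1cc([C@H](O)[C@H](CO[Si](C)(C)C(C)(C)C)Oc2c(OC)cc([C@H]3OC[C@@H](C(=O)N(C)OC)[C@@H]3COCc3ccccc3)cc2OC)ccc1OCc1ccccc1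
F11 | step 14 | (2S,3R,4S)-2-(4-{[(S)-1-[4-(benzyloxy)-3-methoxyphenyl]-3-(tert-butyldimethylsilyloxy)-1-oxopropan-2-yl]oxy}-3,5-dimethoxyphenyl)-3-[(benzyloxy)methyl]-N-methoxy-N-methyltetrahydrofuran-4-carboxamide | COc1cc(C(=O)[C@H](CO[Si](C)(C)C(C)(C)C)Oc2c(OC)cc([C@H]3OC[C@@H](C(=O)N(C)OC)[C@@H]3COCc3ccccc3)cc2OC)ccc1OCc1ccccc1
F12 | step 14 | (2S,3R,4S)-2-(4-{[(1R,2S)-1-[4-(benzyloxy)-3-methoxyphenyl]-3-(tert-butyldimethylsilyloxy)-1-hydroxypropan-2-yl]oxy}-3,5-dimethoxyphenyl)-3-[(benzyloxy)methyl]-N-methoxy-N-methyltetrahydrofuran-4-carboxamide (erythro) | COc1cc([C@@H](O)[C@H](CO[Si](C)(C)C(C)(C)C)Oc2c(OC)cc([C@H]3OC[C@@H](C(=O)N(C)OC)[C@@H]3COCc3ccccc3)cc2OC)ccc1OCc1ccccc1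
F13 | step 17 | (2S,3R,4S)-2-(4-{[(4R,5S)-4-[4-(benzyloxy)-3-methoxyphenyl]-2,2-dimethyl-1,3-dioxan-5-yl]oxy}-3,5-dimethoxyphenyl)-3-[(benzyloxy)methyl]-N-methoxy-N-methyltetrahydrofuran-4-carboxamide | COc1cc([C@H]2OC(C)(C)OC[C@@H]2Oc2c(OC)cc([C@H]3OC[C@@H](C(=O)N(C)OC)[C@@H]3COCc3ccccc3)cc2OC)ccc1OCc1ccccc1
F14 | step 17 | [(2S,3R,4S)-2-(4-{[(4R,5S)-4-[4-(benzyloxy)-3-methoxyphenyl]-2,2-dimethyl-1,3-dioxan-5-yl]oxy}-3,5-dimethoxyphenyl)-3-[(benzyloxy)methyl]tetrahydrofuran-4-yl][4-(benzyloxy)-3,5-dimethoxyphenyl]methanone | COc1cc([C@H]2OC(C)(C)OC[C@@H]2Oc2c(OC)cc([C@H]3OC[C@@H](C(=O)c4cc(OC)c(OCc5ccccc5)c(OC)c4)[C@@H]3COCc3ccccc3)cc2OC)ccc1OCc1ccccc1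
A1 | alternative 1 | trans-3-[(4-allyloxy-3,5-dimethoxyphenyl)(hydroxy)methyl]-4-[2-(4-benzyloxy-3,5-dimethoxyphenyl)-1,3-dithian-2-yl]-5-(menthyloxy)dihydrofuran-2(3H)-one | O=C1O[C@@H](O[C@@H]2C[C@H](C)CC[C@H]2C(C)C)[C@H](C2(c3cc(OC)c(OCc4ccccc4)c(OC)c3)SCCCS2)[C@H]1[C@H](O)c1cc(OC)c(OCC=C)c(OC)c1
A2 | alternative 1 | (5R)-5-(menthyloxy)furan-2(5H)-one | O=C1O[C@@H](O[C@@H]2C[C@H](C)CC[C@H]2C(C)C)C=C1
A3 | alternative 1 | 2-(4-benzyloxy-3,5-dimethoxyphenyl)-1,3-dithiane | COc1cc(C2SCCCS2)cc(OC)c1OCc1ccccc1
A4 | alternative 1 | 4-(allyloxy)-3,5-dimethoxybenzaldehyde | COc1cc(C=O)cc(OC)c1OCC=C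
A5 | alternative 2 | [(2S,3R,4R)-2-(4-allyloxy-3,5-dimethoxyphenyl)-4-(4-tert-butyldimethylsilyloxy-3,5-dimethoxybenzyl)tetrahydrofuran-3-yl]methanol | C=CCOc1c(OC)cc([C@H]2OC[C@H](Cc3cc(OC)c(O[Si](C)(C)C(C)(C)C)c(OC)c3)[C@@H]2CO)cc1OC
A6 | alternative 2 | 2-{(R)-(4-allyloxy-3,5-dimethoxyphenyl)[(E)-3-(4-tert-butyldimethylsilyloxy-3,5-dimethoxyphenyl)allyloxy]methyl}oxirane (either oxirane epimer) | C=CCOc1c(OC)cc([C@@H](OC/C=C/c2cc(OC)c(O[Si](C)(C)C(C)(C)C)c(OC)c2)C2CO2)cc1OC
A7 | alternative 3 | (R)-4-[2-(4-benzyloxy-3,5-dimethoxyphenyl)-1,3-dioxolan-2-yl]dihydrofuran-2(3H)-one | O=C1C[C@@H](C2(c3cc(OC)c(OCc4ccccc4)c(OC)c3)OCCO2)CO1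
A8 | alternative 3 | 3-[2-(4-benzyloxy-3,5-dimethoxyphenyl)-1,3-dioxolan-2-yl]cyclobutan-1-one | O=C1CC(C1)C1(c2cc(OC)c(OCc3ccccc3)c(OC)c2)OCCO1
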